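**Retrosynthetic overview**
- Target ⇐ Horner–Wadsworth–Emmons methylenation (C16=C17) ⇐ reduction of an 11‑ketone while the C15 carbonyl is masked as a phosphonoenolate.
- Rings C and D (bicyclo[3.2.1]octane) ⇐ one base cascade on a spiro δ‑lactone: C8–C14 alkylation, E1cB, C16→C13 Michael addition.
- Key step: the C9–C10 bond, the C10 quaternary centre and the 7,20‑δ‑lactone are made in one MHAT‑initiated 6‑endo radical cyclisation onto an alkylidene β‑keto ester tethered through O20. This replaces the customary Diels–Alder assembly of the lactone/C ring followed by radical D‑ring closure.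
- Ring A with C4/C5 and the 6,19‑γ‑lactone ⇐ catalytic enantioselective Diels–Alder reaction of a (Z)‑configured 1,2‑disubstituted diene with methacrolein.
- Order of ring formation: A → γ‑lactone → spiro δ‑lactone → C → D.

**Assumptions**
- Atom labels C1–C20 follow the ent‑kaurane numbering of the target; "α" is the face of C20, "β" the opposite face.
- The (R)‑oxazaborolidinium catalyst of step 4 is assumed to give the enantiomer drawn for 7 (usual model for 2‑substituted acroleins).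
- Centres that are epimer mixtures or are destroyed later are left undefined in the SMILES: C8 in 20, 21, 23; C16 in 26, 27; the lactol carbon in 10; the C8=C9 geometry in 22.
- TBS = tert‑butyl(dimethyl)silyl.

**Route**

Step 1
Reactants: 1 tert‑butyldimethyl(prop‑2‑yn‑1‑yloxy)silane
Product: 2 ethyl 4‑(TBS‑oxy)but‑2‑ynoate
Conditions: n‑BuLi, THF, −78 °C; ClCO2Et, −78 → 0 °C
Reagents that add atoms: ethyl chloroformate, CCOC(=O)Cl
Why: C‑acylation of the lithium acetylide with a chloroformate; no stereocentre is formed.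

Step 2
Reactants: 2 ethyl 4‑(TBS‑oxy)but‑2‑ynoate
Product: 3 ethyl (2Z)‑3‑[(TBS‑oxy)methyl]penta‑2,4‑dienoate
Conditions: CH2=CHMgBr, CuBr·SMe2, THF, −78 °C; MeOH/H2O quench at −78 °C
Reagents that add atoms: vinylmagnesium bromide, C=C[Mg]Br
Why: syn‑carbocupration (conjugate addition of vinylcopper to the ynoate) with cold protonation puts vinyl and H cis, so the future C6 and C20 carbons are cis on the new alkene (Z).

Step 3
Reactants: 3 ethyl (2Z)‑3‑[(TBS‑oxy)methyl]penta‑2,4‑dienoate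
Product: 5 (2Z)‑3‑[(TBS‑oxy)methyl]penta‑2,4‑dien‑1‑yl acetate, via (2Z)‑3‑[(TBS‑oxy)methyl]penta‑2,4‑dien‑1‑ol 4 (not isolated)
Conditions: DIBAL‑H, CH2Cl2, −78 °C, Rochelle‑salt work‑up; crude alcohol, Ac2O, Et3N, DMAP (cat.), CH2Cl2, 0 °C
Reagents that add atoms: acetic anhydride, CC(=O)OC(C)=O
Why: DIBAL‑H 1,2‑reduction of the enoate and acetylation; the alkene geometry is untouched and the acetate distinguishes O6 from the silylated O20.

Step 4
Reactants: 5 (2Z)‑3‑[(TBS‑oxy)methyl]penta‑2,4‑dien‑1‑yl acetate; 6 methacrolein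
Product: 7 [(1S,6R)‑2‑[(TBS‑oxy)methyl]‑6‑formyl‑6‑methylcyclohex‑2‑en‑1‑yl]methyl acetate
Conditions: (R)‑o‑tolyl‑CBS‑oxazaborolidine (20 mol %), Tf2NH (17 mol %), CH2Cl2, −78 → −40 °C
Reagents that add atoms: none
Why: catalytic enantioselective Diels–Alder reaction (cationic oxazaborolidine Lewis acid); the (E)‑terminal CH2OAc group directs "ortho" bonding, endo approach of the formyl group makes C19 and C6 cis, and the catalyst sets the absolute configuration of the C4 quaternary centre and C5.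

Step 5
Reactants: 7 [(1S,6R)‑2‑[(TBS‑oxy)methyl]‑6‑formyl‑6‑methylcyclohex‑2‑en‑1‑yl]methyl acetate
Product: 9 [(1R,6R)‑2‑[(TBS‑oxy)methyl]‑6‑methylcyclohex‑2‑ene‑1,6‑diyl]dimethanol, via [(1R,6R)‑2‑[(TBS‑oxy)methyl]‑6‑(hydroxymethyl)‑6‑methylcyclohex‑2‑en‑1‑yl]methyl acetate 8 (not isolated)
Conditions: NaBH4, MeOH, 0 °C; then K2CO3, rt
Reagents that add atoms: none
Why: borohydride reduction of the aldehyde followed by methanolysis (transesterification) of the acetate in the same flask; no stereocentre is touched.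

Step 6
Reactants: 9 [(1R,6R)‑2‑[(TBS‑oxy)methyl]‑6‑methylcyclohex‑2‑ene‑1,6‑diyl]dimethanol
Product: 11 (3aR,7aR)‑7‑[(TBS‑oxy)methyl]‑3a‑methyl‑3a,4,5,7a‑tetrahydro‑2‑benzofuran‑1(3H)‑one, via (3aR,7aR)‑7‑[(TBS‑oxy)methyl]‑3a‑methyl‑1,3,3a,4,5,7a‑hexahydro‑2‑benzofuran‑1‑ol 10 (not isolated)
Conditions: TEMPO (20 mol %), PhI(OAc)2 (2.4 equiv), CH2Cl2, rt
Reagents that add atoms: none
Why: TEMPO/PhI(OAc)2 oxidative lactonisation: the less hindered C6 carbinol is oxidised first (C19–OH is neopentylic), the aldehyde is trapped by O19 as lactol and oxidised on, giving the cis‑fused γ‑lactone with C6 as carbonyl (cis fusion is also the thermodynamic one, C5 being epimerisable).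

Step 7
Reactants: 11 (3aR,7aR)‑7‑[(TBS‑oxy)methyl]‑3a‑methyl‑3a,4,5,7a‑tetrahydro‑2‑benzofuran‑1(3H)‑one
Product: 12 (3aR,7aR)‑7‑(hydroxymethyl)‑3a‑methyl‑3a,4,5,7a‑tetrahydro‑2‑benzofuran‑1(3H)‑one
Conditions: HF·pyridine, THF, 0 °C → rt
Reagents that add atoms: none
Why: fluoride desilylation under non‑basic conditions, which avoids migration of the β,γ‑alkene into conjugation with the lactone.

Step 8
Reactants: 13 (diethoxyphosphoryl)acetic acid; 14 Meldrum's acid (2,2‑dimethyl‑1,3‑dioxane‑4,6‑dione)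
Product: 15 5‑[(diethoxyphosphoryl)acetyl]‑2,2‑dimethyl‑1,3‑dioxane‑4,6‑dione
Conditions: DCC, DMAP, CH2Cl2, 0 °C → rt
Reagents that add atoms: none
Why: carbodiimide‑mediated C‑acylation of Meldrum's acid (acyl‑Meldrum's acid synthesis); no stereocentre.

Step 9
Reactants: 16 ethyl (3S)‑4‑chloro‑3‑hydroxybutanoate
Product: 17 ethyl (3S)‑3‑(TBS‑oxy)‑4‑chlorobutanoate
Conditions: TBSCl, imidazole, DMF, rt
Reagents that add atoms: tert‑butyldimethylsilyl chloride, CC(C)(C)[Si](C)(C)Cl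
Why: O‑silylation; the chiral‑pool centre becomes C13 and places its oxygen trans to the later C15 arm.

Step 10
Reactants: 17 ethyl (3S)‑3‑(TBS‑oxy)‑4‑chlorobutanoate
Product: 18 (4S)‑4‑(TBS‑oxy)‑1,5‑dichloropentan‑2‑one
Conditions: ICH2Cl, MeLi·LiBr, THF, −78 °C; AcOH quench
Reagents that add atoms: chloroiodomethane, ClCI
Why: halomethyllithium homologation of an ester: LiCH2Cl adds once and the tetrahedral intermediate collapses only on quench, giving the α‑chloro ketone without touching the stereocentre.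

Step 11
Reactants: 12 (3aR,7aR)‑7‑(hydroxymethyl)‑3a‑methyl‑3a,4,5,7a‑tetrahydro‑2‑benzofuran‑1(3H)‑one; 15 5‑[(diethoxyphosphoryl)acetyl]‑2,2‑dimethyl‑1,3‑dioxane‑4,6‑dione
Product: 19 [(3aR,7aR)‑3a‑methyl‑1‑oxo‑1,3,3a,4,5,7a‑hexahydro‑2‑benzofuran‑7‑yl]methyl 4‑(diethoxyphosphoryl)‑3‑oxobutanoate
Conditions: PhMe, 85 °C
Reagents that add atoms: none
Why: thermolysis of the acyl Meldrum's acid gives an acylketene that is trapped by the primary allylic alcohol (neutral β‑keto ester synthesis), so the base‑sensitive β,γ‑unsaturated lactone is not disturbed.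

Step 12
Reactants: 19 [(3aR,7aR)‑3a‑methyl‑1‑oxo‑1,3,3a,4,5,7a‑hexahydro‑2‑benzofuran‑7‑yl]methyl 4‑(diethoxyphosphoryl)‑3‑oxobutanoate; 18 (4S)‑4‑(TBS‑oxy)‑1,5‑dichloropentan‑2‑one
Product: 20 [(3aR,7aR)‑3a‑methyl‑1‑oxo‑1,3,3a,4,5,7a‑hexahydro‑2‑benzofuran‑7‑yl]methyl 2‑[(4S)‑4‑(TBS‑oxy)‑5‑chloro‑2‑oxopentyl]‑4‑(diethoxyphosphoryl)‑3‑oxobutanoate (C8 epimers)
Conditions: K2CO3 (1.2 equiv), NaI (0.2 equiv), acetone, rt
Reagents that add atoms: none
Why: SN2 C‑alkylation of the β‑keto ester carbon C8 (the most acidic site) by the α‑chloro ketone with Finkelstein assistance; the unactivated CH2Cl does not react and the new C8 centre is erased in step 13.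

Step 13
Reactants: 20 the alkylated β‑keto ester
Product: 22 [(3aR,7aR)‑3a‑methyl‑1‑oxo‑1,3,3a,4,5,7a‑hexahydro‑2‑benzofuran‑7‑yl]methyl 2‑[(4S)‑4‑(TBS‑oxy)‑5‑chloro‑2‑oxopentylidene]‑4‑(diethoxyphosphoryl)‑3‑oxobutanoate (E/Z), via the 2‑bromo derivative of 20 21 (not isolated)
Conditions: NaH (1.0 equiv), THF, 0 °C; NBS, −20 °C; then Et3N, 0 °C → rt
Reagents that add atoms: none
Why: bromination of the C8 sodium enolate and E1cB dehydrobromination (C9–H is α to the C11 ketone) give the alkylidene 1,3‑dicarbonyl radical acceptor; the alkene geometry is inconsequential.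

Step 14
Reactants: 22 the alkylidene β‑keto ester
Product: 23 spiro bis‑lactone: 7,20‑δ‑lactone spiro‑fused at C10 to ring A (6,19‑γ‑lactone), C8 bearing H and the (diethoxyphosphoryl)acetyl group (C15–C16), C9 bearing the (3S)‑4‑chloro‑3‑(TBS‑oxy)butanoyl chain (C11–C14); C4, C5, C9, C10 as in 28, C8 epimers
Conditions: Fe(acac)3 (30 mol %), PhSiH3 (2.5 equiv), EtOH–(CH2OH)2 5:1, 0.005 M, 40 °C, Ar
Reagents that add atoms: none
Why: Proposed new method: an iron hydride transfers H• to C1 of the trisubstituted alkene (Mukaiyama‑type MHAT), the tertiary C10 radical adds 6‑endo to C9 of the triply activated alkylidene tethered through the O20 ester (polarity‑matched Giese addition; closest known reaction is the Fe(acac)3/PhSiH3 reductive olefin coupling and its intramolecular variants), and the 1,3‑dicarbonyl radical is reduced and protonated; C9 bonds to the convex β‑face of the cis‑fused lactone (anti to C5–C6), and a chair‑like transition state with C5 and the C9 acyl chain both equatorial sets C9 relative to C10.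

Step 15
Reactants: 23 the spiro bis‑lactone
Product: 26 16‑(diethoxyphosphoryl)‑11,15‑dioxo‑17‑nor‑6,7‑seco‑ent‑kaurane‑6,19:7,20‑diolide (C16 epimers), via the ring‑C‑closed 13α‑(TBS‑oxy)‑11‑ketone 24 (not isolated), via the ring‑C 12‑en‑11‑one 25 (not isolated)
Conditions: Cs2CO3 (1.1 equiv), NaI (0.3 equiv), MeCN, 45 °C; then DBU (3 equiv), 70 °C
Reagents that add atoms: none
Why: intramolecular 6‑exo‑tet C‑alkylation of the β‑keto lactone enolate by C14, which the C9 tether delivers cis to C11 (sets the C8 quaternary centre), then E1cB loss of silanolate to the enone and 5‑exo intramolecular Michael addition of the phosphonate‑stabilised C16 carbanion from the axial C15 arm (sets C13 by bridging).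

Step 16
Reactants: 26 the 11,15‑dioxo phosphonate
Product: 27 16‑(diethoxyphosphoryl)‑11α‑hydroxy‑15‑oxo‑17‑nor‑6,7‑seco‑ent‑kaurane‑6,19:7,20‑diolide (C16 epimers)
Conditions: NaH (1.1 equiv), THF, 0 °C; then NaBH4, EtOH, −20 °C; aq. NH4Cl
Reagents that add atoms: none
Why: chemoselective borohydride reduction with the C15 carbonyl protected in situ as the sodium phosphonoenolate; hydride adds axially from the β‑face (over the flat, enolised C15–C16 bridge) because the α‑face is blocked by the axial C9–C10 bond and ring A, giving the equatorial 11α‑alcohol.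

Step 17
Reactants: 27 the 11α‑hydroxy phosphonate
Product: 28 ludongnin A
Conditions: 37 % aq. CH2O (5 equiv), K2CO3 (2 equiv), THF, 0 °C → rt
Reagents that add atoms: formaldehyde, C=O
Why: Horner–Wadsworth–Emmons olefination of the β‑keto phosphonate with formaldehyde installs the exocyclic C16=C17 enone directly; no stereocentre is affected.

**Compound list**
1 | tert‑butyldimethyl(prop‑2‑yn‑1‑yloxy)silane | C#CCO[Si](C)(C)C(C)(C)C | starting material
2 | ethyl 4‑(TBS‑oxy)but‑2‑ynoate | CCOC(=O)C#CCO[Si](C)(C)C(C)(C)C | intermediate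
3 | ethyl (2Z)‑3‑[(TBS‑oxy)methyl]penta‑2,4‑dienoate | C=C/C(CO[Si](C)(C)C(C)(C)C)=C/C(=O)OCC | intermediate
4 | (2Z)‑3‑[(TBS‑oxy)methyl]penta‑2,4‑dien‑1‑ol | C=C/C(CO[Si](C)(C)C(C)(C)C)=C/CO | intermediate
5 | (2Z)‑3‑[(TBS‑oxy)methyl]penta‑2,4‑dien‑1‑yl acetate | C=C/C(CO[Si](C)(C)C(C)(C)C)=C/COC(C)=O | intermediate
6 | methacrolein | C=C(C)C=O | starting material
7 | [(1S,6R)‑2‑[(TBS‑oxy)methyl]‑6‑formyl‑6‑methylcyclohex‑2‑en‑1‑yl]methyl acetate | O=C[C@]1(C)CCC=C(CO[Si](C)(C)C(C)(C)C)[C@@H]1COC(C)=O | intermediate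
8 | [(1R,6R)‑2‑[(TBS‑oxy)methyl]‑6‑(hydroxymethyl)‑6‑methylcyclohex‑2‑en‑1‑yl]methyl acetate | OC[C@]1(C)CCC=C(CO[Si](C)(C)C(C)(C)C)[C@@H]1COC(C)=O | intermediate
9 | [(1R,6R)‑2‑[(TBS‑oxy)methyl]‑6‑methylcyclohex‑2‑ene‑1,6‑diyl]dimethanol | OC[C@]1(C)CCC=C(CO[Si](C)(C)C(C)(C)C)[C@@H]1CO | intermediate
10 | (3aR,7aR)‑7‑[(TBS‑oxy)methyl]‑3a‑methyl‑1,3,3a,4,5,7a‑hexahydro‑2‑benzofuran‑1‑ol | OC1OC[C@]2(C)CCC=C(CO[Si](C)(C)C(C)(C)C)[C@H]12 | intermediate
11 | (3aR,7aR)‑7‑[(TBS‑oxy)methyl]‑3a‑methyl‑3a,4,5,7a‑tetrahydro‑2‑benzofuran‑1(3H)‑one | O=C1OC[C@]2(C)CCC=C(CO[Si](C)(C)C(C)(C)C)[C@H]12 | intermediate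
12 | (3aR,7aR)‑7‑(hydroxymethyl)‑3a‑methyl‑3a,4,5,7a‑tetrahydro‑2‑benzofuran‑1(3H)‑one | O=C1OC[C@]2(C)CCC=C(CO)[C@H]12 | intermediate
13 | (diethoxyphosphoryl)acetic acid | CCOP(=O)(CC(=O)O)OCC | starting material
14 | Meldrum's acid | CC1(C)OC(=O)CC(=O)O1 | starting material
15 | 5‑[(diethoxyphosphoryl)acetyl]‑2,2‑dimethyl‑1,3‑dioxane‑4,6‑dione | CCOP(=O)(CC(=O)C1C(=O)OC(C)(C)OC1=O)OCC | intermediate
16 | ethyl (3S)‑4‑chloro‑3‑hydroxybutanoate | CCOC(=O)C[C@H](O)CCl | starting material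
17 | ethyl (3S)‑3‑(TBS‑oxy)‑4‑chlorobutanoate | CCOC(=O)C[C@H](O[Si](C)(C)C(C)(C)C)CCl | intermediate
18 | (4S)‑4‑(TBS‑oxy)‑1,5‑dichloropentan‑2‑one | ClCC(=O)C[C@H](O[Si](C)(C)C(C)(C)C)CCl | intermediate
19 | [(3aR,7aR)‑3a‑methyl‑1‑oxo‑1,3,3a,4,5,7a‑hexahydro‑2‑benzofuran‑7‑yl]methyl 4‑(diethoxyphosphoryl)‑3‑oxobutanoate | CCOP(=O)(OCC)CC(=O)CC(=O)OCC1=CCC[C@@]2(C)COC(=O)[C@@H]12 | intermediate
20 | 2‑[(4S)‑4‑(TBS‑oxy)‑5‑chloro‑2‑oxopentyl] derivative of 19 (C8 epimers) | CCOP(=O)(OCC)CC(=O)C(CC(=O)C[C@H](O[Si](C)(C)C(C)(C)C)CCl)C(=O)OCC1=CCC[C@@]2(C)COC(=O)[C@@H]12 | intermediate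
21 | 2‑bromo derivative of 20 | CCOP(=O)(OCC)CC(=O)C(Br)(CC(=O)C[C@H](O[Si](C)(C)C(C)(C)C)CCl)C(=O)OCC1=CCC[C@@]2(C)COC(=O)[C@@H]12 | intermediate
22 | 2‑[(4S)‑4‑(TBS‑oxy)‑5‑chloro‑2‑oxopentylidene] derivative of 19 (E/Z) | CCOP(=O)(OCC)CC(=O)C(=CC(=O)C[C@H](O[Si](C)(C)C(C)(C)C)CCl)C(=O)OCC1=CCC[C@@]2(C)COC(=O)[C@@H]12 | intermediate
23 | spiro bis‑lactone (7,20‑δ‑lactone spiro at C10 to ring A/γ‑lactone; C8 (diethoxyphosphoryl)acetyl, C9 (3S)‑4‑chloro‑3‑(TBS‑oxy)butanoyl; C8 epimers) | CCOP(=O)(OCC)CC(=O)C1C(=O)OC[C@]2(CCC[C@@]3(C)COC(=O)[C@H]32)[C@@H]1C(=O)C[C@H](O[Si](C)(C)C(C)(C)C)CCl | intermediate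
24 | ring‑C‑closed 13α‑(TBS‑oxy)‑11‑oxo bis‑lactone, C8 bearing the (diethoxyphosphoryl)acetyl group | CCOP(=O)(OCC)CC(=O)[C@]23C[C@@H](O[Si](C)(C)C(C)(C)C)CC(=O)[C@H]2[C@@]1(CCC[C@@]2(C)COC(=O)[C@H]21)COC3=O | intermediate
25 | ring‑C 12‑en‑11‑one bis‑lactone, C8 bearing the (diethoxyphosphoryl)acetyl group | CCOP(=O)(OCC)CC(=O)[C@]23CC=CC(=O)[C@H]2[C@@]1(CCC[C@@]2(C)COC(=O)[C@H]21)COC3=O | intermediate
26 | 16‑(diethoxyphosphoryl)‑11,15‑dioxo‑17‑nor‑6,7‑seco‑ent‑kaurane‑6,19:7,20‑diolide (C16 epimers) | CCOP(=O)(OCC)C1C(=O)[C@]23C[C@H]1CC(=O)[C@H]2[C@@]1(CCC[C@@]2(C)COC(=O)[C@H]21)COC3=O | intermediate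
27 | 16‑(diethoxyphosphoryl)‑11α‑hydroxy‑15‑oxo‑17‑nor‑6,7‑seco‑ent‑kaurane‑6,19:7,20‑diolide (C16 epimers) | CCOP(=O)(OCC)C1C(=O)[C@]23C[C@H]1C[C@@H](O)[C@H]2[C@@]1(CCC[C@@]2(C)COC(=O)[C@H]21)COC3=O | intermediate
28 | ludongnin A | C=C1C(=O)[C@]23C[C@H]1C[C@@H](O)[C@H]2[C@@]1(CCC[C@@]2(C)COC(=O)[C@H]21)COC3=O | target

**Step count**
Total: 17 steps. Longest linear sequence: 14 steps (steps 1–7, then 11–17).

**Three steps most likely to fail, with fallbacks**

Step 14 (MHAT 6‑endo spirolactonisation). The ester tether prefers the unreactive s‑trans rotamer, simple reduction or isomerisation of the alkene can compete, and the C9/C10 selectivity rests on a transition‑state model. The fallback makes the C9–C10 bond intermolecularly and closes the lactone afterwards; it sets out from 12 (with 15 and 18 as the other building blocks) and comes back at 23. Heating 15 in ethanol gives ethyl 4‑(diethoxyphosphoryl)‑3‑oxobutanoate F1. Alkylation with 18 (K2CO3, NaI) gives ethyl 2‑[(4S)‑4‑(TBS‑oxy)‑5‑chloro‑2‑oxopentyl]‑4‑(diethoxyphosphoryl)‑3‑oxobutanoate F2. NaH/NBS gives the 2‑bromo ester F3, and Et3N then gives the alkylidene ester F4. Fe(acac)3/PhSiH3 coupling of 12 (1 equiv) with F4 (3 equiv) gives the open‑chain hydroxy ethyl ester adduct F5. Heating F5 in toluene (110 °C, loss of ethanol) closes the δ‑lactone to 23. In this variant C9 is controlled only by the acyclic addition, so the 9‑epimer may have to be separated.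

Step 15 (alkylation / E1cB / Michael cascade). The silanolate is a poor leaving group for the E1cB stage, and before ring C is closed the phosphonate carbanion could attack the C11 ketone. The fallback runs the sequence stepwise and closes ring D by a different bond‑forming mode; it sets out from 24, isolated after the carbonate stage, and comes back at 26. HF·pyridine gives the 13α‑hydroxy‑11‑ketone F6 and MsCl/Et3N gives the 13α‑mesylate F7. K2CO3/18‑crown‑6 in toluene then closes ring D by direct 5‑exo‑tet displacement of the equatorial mesylate by the phosphonate carbanion (inversion at C13; the (S)‑side chain places this leaving group trans to the C15 arm), or by elimination/Michael addition.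

Step 16 (C11 reduction). The enolate masking of C15 may be incomplete, and hydride could attack C11 from the wrong face. The fallback replaces masking by global reduction and selective re‑oxidation; it sets out from 26 and comes back at 28. Olefination first (K2CO3, aq. CH2O) gives 11,15‑dioxo‑6,7‑seco‑ent‑kaur‑16‑ene‑6,19:7,20‑diolide F8. Luche reduction (NaBH4, CeCl3, MeOH, −40 °C) reduces both ketones to the 11α,15‑diol F9. MnO2 in CH2Cl2 re‑oxidises only the allylic C15 carbinol and gives 28.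

**Further compounds**
F1 | step 14 | ethyl 4‑(diethoxyphosphoryl)‑3‑oxobutanoate | CCOC(=O)CC(=O)CP(=O)(OCC)OCC
F2 | step 14 | ethyl 2‑[(4S)‑4‑(TBS‑oxy)‑5‑chloro‑2‑oxopentyl]‑4‑(diethoxyphosphoryl)‑3‑oxobutanoate | CCOC(=O)C(CC(=O)C[C@H](O[Si](C)(C)C(C)(C)C)CCl)C(=O)CP(=O)(OCC)OCC
F3 | step 14 | ethyl 2‑bromo‑2‑[(4S)‑4‑(TBS‑oxy)‑5‑chloro‑2‑oxopentyl]‑4‑(diethoxyphosphoryl)‑3‑oxobutanoate | CCOC(=O)C(Br)(CC(=O)C[C@H](O[Si](C)(C)C(C)(C)C)CCl)C(=O)CP(=O)(OCC)OCC
F4 | step 14 | ethyl 2‑[(4S)‑4‑(TBS‑oxy)‑5‑chloro‑2‑oxopentylidene]‑4‑(diethoxyphosphoryl)‑3‑oxobutanoate | CCOC(=O)C(=CC(=O)C[C@H](O[Si](C)(C)C(C)(C)C)CCl)C(=O)CP(=O)(OCC)OCC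
F5 | step 14 | open‑chain hydroxy ethyl ester adduct (C9–C10 bond formed, C20–OH free) | CCOC(=O)C(C(=O)CP(=O)(OCC)OCC)C(C(=O)C[C@H](O[Si](C)(C)C(C)(C)C)CCl)[C@]1(CO)CCC[C@@]2(C)COC(=O)[C@H]21
F6 | step 15 | 13α‑hydroxy‑11‑ketone (desilylated 24) | CCOP(=O)(OCC)CC(=O)[C@]23C[C@@H](O)CC(=O)[C@H]2[C@@]1(CCC[C@@]2(C)COC(=O)[C@H]21)COC3=O
F7 | step 15 | 13α‑mesylate of F6 | CCOP(=O)(OCC)CC(=O)[C@]23C[C@@H](OS(C)(=O)=O)CC(=O)[C@H]2[C@@]1(CCC[C@@]2(C)COC(=O)[C@H]21)COC3=O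
F8 | step 16 | 11,15‑dioxo‑6,7‑seco‑ent‑kaur‑16‑ene‑6,19:7,20‑diolide | C=C1C(=O)[C@]23C[C@H]1CC(=O)[C@H]2[C@@]1(CCC[C@@]2(C)COC(=O)[C@H]21)COC3=O
F9 | step 16 | 11α,15‑dihydroxy‑6,7‑seco‑ent‑kaur‑16‑ene‑6,19:7,20‑diolide | C=C1C(O)[C@]23C[C@H]1C[C@@H](O)[C@H]2[C@@]1(CCC[C@@]2(C)COC(=O)[C@H]21)COC3=O
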